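**Strategy.** The route rests on cutting ring C between C3 and C4. Each of these carbons bears an oxygen, so the 3-hydroxy-4-pyranone is a tautomer of a chroman-3,4-dione, and the bond between them unites two carbons that are each normally electrophilic. A triazolylidene carbene inverts the polarity of the ring A aldehyde carbon (C4), which then acylates itself with the tethered ester carbon (C3). One operation forms C3–C4, closes ring C and, after enolisation, gives the flavonol. The substrate is a racemic methyl 2-aryl-2-(2-formylaryloxy)acetate whose O1–C2 ether already joins ring A, carrying the C8 1,1-dimethylallyl group, to ring B, with the three phenols as MOM ethers.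

Key step: step 13

Assumption: 2-bromo-4,5-dihydroxybenzaldehyde (9) and tributyl(3-methylbut-2-en-1-yl)stannane (22) are bought; 9 is otherwise one BBr3 demethylation from 2-bromo-4,5-dimethoxybenzaldehyde.
Design remark: substrate 25 keeps an unactivated methyl ester, because an activated ester would acylate the free carbene and acidify C2–H further; MOM ethers on O5, O7 and O5' are stable to carbonate and are removed together at the end.

**Ring A aldehyde (steps 1–4)**

Step 1
Reactants: 1 phloroglucinol
Product: 2 3,5-bis(methoxymethoxy)phenol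
Conditions: MOMCl (2.1 equiv), i-Pr2NEt, DMF, 0 °C to rt; chromatography
Reagents that add atoms: chloromethyl methyl ether, COCCl
Why: Williamson-type O-alkylation with an α-chloro ether: the three hydroxyls of 1 are equivalent, so two equivalents of electrophile should make the bis-ether the main member of a statistical set, from which the mono- and tris-ethers are separated and recycled.

Step 2
Reactants: 2 3,5-bis(methoxymethoxy)phenol; 3 prenyl bromide
Product: 4 1,3-bis(methoxymethoxy)-5-[(3-methylbut-2-en-1-yl)oxy]benzene
Conditions: K2CO3, acetone, reflux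
Reagents that add atoms: none
Why: Williamson ether synthesis: the single phenoxide of 2 should attack the primary allylic bromide at oxygen by SN2, the two acetal ethers being inert to carbonate.

Step 3
Reactants: 4 1,3-bis(methoxymethoxy)-5-[(3-methylbut-2-en-1-yl)oxy]benzene
Product: 6 3,5-bis(methoxymethoxy)-2-(2-methylbut-3-en-2-yl)phenol, via ortho-dienone 5 (not isolated)
Conditions: PhNEt2, 190 °C, sealed tube, Ar
Reagents that add atoms: none
Why: Aromatic Claisen rearrangement: the [3,3] shift transposes the allyl unit so that its tertiary carbon bonds to either of the two equivalent ortho carbons, and in the basic aniline solvent dienone 5 should enolise to the phenol faster than it undergoes a Cope shift to the para carbon.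

Step 4
Reactants: 6 3,5-bis(methoxymethoxy)-2-(2-methylbut-3-en-2-yl)phenol
Product: 8 2-hydroxy-4,6-bis(methoxymethoxy)-3-(2-methylbut-3-en-2-yl)benzaldehyde, via salicyl alcohol 7 (not isolated)
Conditions: MgCl2, Et3N, (CH2O)n, MeCN, reflux
Reagents that add atoms: paraformaldehyde (as formaldehyde), C=O
Why: Magnesium-mediated ortho-formylation of a phenol (Casnati–Skattebøl reaction): the magnesium phenoxide delivers formaldehyde only to the one free ortho carbon and the benzylic alkoxide 7 is oxidised by hydride transfer to a second formaldehyde, so the formyl group should enter next to the hydroxyl and not between the two MOM ethers.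

**Ring B mandelate (steps 5–11)**

Step 5
Reactants: 9 2-bromo-4,5-dihydroxybenzaldehyde; 10 3-chloro-3-methylbut-1-yne
Product: 11 2-bromo-5-hydroxy-4-[(2-methylbut-3-yn-2-yl)oxy]benzaldehyde
Conditions: DBU (1.1 equiv), CuCl2·2H2O (cat.), MeCN, 0 °C
Reagents that add atoms: none
Why: Copper-catalysed O-propargylation of a phenol with a tertiary propargylic chloride: one equivalent of amidine base should ionise only the more acidic hydroxyl para to the formyl group, the same acidity difference that governs mono-alkylation of 3,4-dihydroxybenzaldehyde.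

Step 6
Reactants: 11 2-bromo-5-hydroxy-4-[(2-methylbut-3-yn-2-yl)oxy]benzaldehyde
Product: 12 2-bromo-5-hydroxy-4-[(2-methylbut-3-en-2-yl)oxy]benzaldehyde
Conditions: H2 (1 atm), Pd/CaCO3 poisoned with Pb(OAc)2, quinoline, EtOAc, rt
Reagents that add atoms: none
Why: Lindlar semi-hydrogenation: the poisoned palladium surface should reduce the terminal alkyne to the alkene and stop, leaving the aryl bromide and the aldehyde untouched.

Step 7
Reactants: 12 2-bromo-5-hydroxy-4-[(2-methylbut-3-en-2-yl)oxy]benzaldehyde
Product: 15 5-bromo-8-hydroxy-2,2-dimethylchroman-6-carbaldehyde, via ortho-dienone 13 (not isolated), via prenylcatechol 14 (not isolated)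
Conditions: o-xylene, 135 °C; then p-TsOH·H2O (cat.), 90 °C
Reagents that add atoms: none
Why: Aromatic Claisen rearrangement followed by acid-catalysed hydroalkoxylation: the [3,3] shift can only end at the single ortho carbon that bears hydrogen (next to bromine) and turns the 1,1-dimethylallyl ether into a C-prenyl group, whose Markovnikov protonation lets the adjacent hydroxyl close the six-membered 2,2-dimethylchroman ring.

Step 8
Reactants: 15 5-bromo-8-hydroxy-2,2-dimethylchroman-6-carbaldehyde
Product: 16 5-bromo-8-(methoxymethoxy)-2,2-dimethylchroman-6-carbaldehyde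
Conditions: MOMCl, i-Pr2NEt, CH2Cl2, 0 °C to rt
Reagents that add atoms: chloromethyl methyl ether, COCCl
Why: Williamson-type O-alkylation: the only remaining phenol should be capped as its MOM ether under mild amine-base conditions that do not touch the aldehyde or the aryl bromide.

Step 9
Reactants: 16 5-bromo-8-(methoxymethoxy)-2,2-dimethylchroman-6-carbaldehyde
Product: 20 racemic 2-[5-bromo-8-(methoxymethoxy)-2,2-dimethylchroman-6-yl]-2-hydroxyacetic acid, via tribromomethyl carbinol 17 (not isolated), via dibromo-epoxide 18 (not isolated), via acyl bromide 19 (not isolated)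
Conditions: CHBr3, KOH, LiCl, 1,4-dioxane/H2O, 0–5 °C; then aq. NaHSO4 to pH 3, 0 °C
Reagents that add atoms: bromoform, BrC(Br)Br; potassium hydroxide, [K+].[OH-]
Why: Jocic–Reeve reaction in its bromoform variant: tribromomethyl anion adds to the aldehyde, the alkoxide closes to a gem-dibromo-epoxide that hydroxide opens at the benzylic carbon, and the acyl bromide is hydrolysed, which should give the mandelic acid without the strong acid that cyanohydrin hydrolysis would need; the new stereocentre forms without control and is erased in step 13.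

Step 10
Reactants: 20 racemic 2-[5-bromo-8-(methoxymethoxy)-2,2-dimethylchroman-6-yl]-2-hydroxyacetic acid
Product: 21 racemic methyl 2-[5-bromo-8-(methoxymethoxy)-2,2-dimethylchroman-6-yl]-2-hydroxyacetate
Conditions: MeI, KHCO3, DMF, rt
Reagents that add atoms: iodomethane, CI
Why: Carboxylate O-alkylation by SN2: hydrogencarbonate should ionise only the carboxylic acid, so iodomethane gives the methyl ester and leaves the secondary hydroxyl free.

Step 11
Reactants: 21 racemic methyl 2-[5-bromo-8-(methoxymethoxy)-2,2-dimethylchroman-6-yl]-2-hydroxyacetate; 22 tributyl(3-methylbut-2-en-1-yl)stannane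
Product: 23 racemic methyl 2-hydroxy-2-[8-(methoxymethoxy)-2,2-dimethyl-5-(3-methylbut-2-en-1-yl)chroman-6-yl]acetate
Conditions: Pd(PPh3)4 (10 mol%), DMF, 100 °C, Ar
Reagents that add atoms: none
Why: Stille cross-coupling: zerovalent palladium inserts into the aryl–bromine bond, the allylstannane transmetalates, and reductive elimination from the η3-allyl complex at its less hindered terminus should give the linear prenyl arene, the neutral conditions sparing the free hydroxyl, the ester and the MOM ether.

**Union, ring closure and deprotection (steps 12–14)**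

Step 12
Reactants: 23 racemic methyl 2-hydroxy-2-[8-(methoxymethoxy)-2,2-dimethyl-5-(3-methylbut-2-en-1-yl)chroman-6-yl]acetate; 8 2-hydroxy-4,6-bis(methoxymethoxy)-3-(2-methylbut-3-en-2-yl)benzaldehyde
Product: 25 racemic methyl 2-[2-formyl-3,5-bis(methoxymethoxy)-6-(2-methylbut-3-en-2-yl)phenoxy]-2-[8-(methoxymethoxy)-2,2-dimethyl-5-(3-methylbut-2-en-1-yl)chroman-6-yl]acetate, via mesylate 24 (not isolated)
Conditions: Ms2O (1.0 equiv), i-Pr2NEt, CH2Cl2, −20 °C; evaporation; then 8, Cs2CO3, DMF, 0 °C to rt
Reagents that add atoms: none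
Why: Sulfonylation followed by Williamson etherification: the mesylate of the α-hydroxy ester is an activated secondary electrophile (SN2 next to a carbonyl group), and the caesium phenoxide of 8, although flanked by two substituents, should displace it below room temperature before base can promote aldol closure; the stereocentre stays racemic.

Step 13
Reactants: 25 racemic methyl 2-[2-formyl-3,5-bis(methoxymethoxy)-6-(2-methylbut-3-en-2-yl)phenoxy]-2-[8-(methoxymethoxy)-2,2-dimethyl-5-(3-methylbut-2-en-1-yl)chroman-6-yl]acetate
Product: 28 5,7,5'-tris(methoxymethyl) ether of Broussoflavonol E, via hydroxy-enamine 26 (not isolated), via chroman-3,4-dione 27 (not isolated)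
Conditions: 2-(pentafluorophenyl)-6,7-dihydro-5H-pyrrolo[2,1-c][1,2,4]triazol-2-ium tetrafluoroborate (20 mol%), K2CO3 (1.5 equiv), 4 Å molecular sieves, degassed THF (0.02 M), 40 °C, Ar; then aq. NH4Cl
Reagents that add atoms: none
Why: Proposed new method: the triazolylidene freed by carbonate adds to the aldehyde carbon of 25 (future C4) and proton transfer gives hydroxy-enamine 26, whose nucleophilic carbon attacks the tethered ester carbonyl (future C3); loss of methoxide and then of the carbene gives chroman-3,4-dione 27, which enolises through its C2–H to the aromatic, internally hydrogen-bonded 3-hydroxy-4-pyranone. The closest known reaction types are the carbene-catalysed intramolecular crossed benzoin reaction of aldehydes with tethered ketones, which gives 3-hydroxychroman-4-ones, and the analogous closure onto a tethered nitrile; a carboxylic ester has not been shown as the acceptor. Ring C is closed in a 6-exo-trig mode, the new ring holding O1, C2, C3, C4, C4a and C8a with the ester C=O outside it. No stereocentre is created, and the racemic centre at C2 is erased by the enolisation. The step needs the hindered, electron-rich aldehyde to form the acyl anion equivalent and acylate internally faster than it dimerises or is attacked by the C2 enolate in an aldol closure: the two ortho substituents block the bimolecular benzoin path, the small electron-poor N-pentafluorophenyl catalyst can still reach the carbonyl, the unactivated methyl ester cannot acylate the carbene, and the aldolate (quaternary C2, unable to dehydrate) forms reversibly. Tautomerisation to the flavonolate is irreversible and should pull every preceding equilibrium forward.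

Step 14
Reactants: 28 5,7,5'-tris(methoxymethyl) ether of Broussoflavonol E
Product: 29 Broussoflavonol E
Conditions: HCl (3 M aq.)/MeOH (1:5), THF, 40 °C
Reagents that add atoms: none
Why: Acid-catalysed acetal cleavage (MOM ether removal): mild methanolic hydrochloric acid should release the three phenols as dimethoxymethane forms, under conditions gentle enough to leave uncyclised both the terminal alkene of the 1,1-dimethylallyl group and the prenyl group, which has no ortho hydroxyl.

**Compound list**

1 | phloroglucinol (benzene-1,3,5-triol) | Oc1cc(O)cc(O)c1 | starting material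
2 | 3,5-bis(methoxymethoxy)phenol | COCOc1cc(O)cc(OCOC)c1 | intermediate
3 | prenyl bromide (1-bromo-3-methylbut-2-ene) | CC(C)=CCBr | starting material
4 | 1,3-bis(methoxymethoxy)-5-[(3-methylbut-2-en-1-yl)oxy]benzene | COCOc1cc(OCOC)cc(OCC=C(C)C)c1 | intermediate
5 | racemic 3,5-bis(methoxymethoxy)-6-(2-methylbut-3-en-2-yl)cyclohexa-2,4-dien-1-one | O=C1C=C(OCOC)C=C(OCOC)C1C(C)(C)C=C | intermediate (not isolated)
6 | 3,5-bis(methoxymethoxy)-2-(2-methylbut-3-en-2-yl)phenol | Oc1cc(OCOC)cc(OCOC)c1C(C)(C)C=C | intermediate
7 | 2-(hydroxymethyl)-3,5-bis(methoxymethoxy)-6-(2-methylbut-3-en-2-yl)phenol (present as its magnesium alkoxide) | OCc1c(O)c(C(C)(C)C=C)c(OCOC)cc1OCOC | intermediate (not isolated)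
8 | 2-hydroxy-4,6-bis(methoxymethoxy)-3-(2-methylbut-3-en-2-yl)benzaldehyde | O=Cc1c(O)c(C(C)(C)C=C)c(OCOC)cc1OCOC | intermediate
9 | 2-bromo-4,5-dihydroxybenzaldehyde | O=Cc1cc(O)c(O)cc1Br | starting material
10 | 3-chloro-3-methylbut-1-yne | C#CC(C)(C)Cl | starting material
11 | 2-bromo-5-hydroxy-4-[(2-methylbut-3-yn-2-yl)oxy]benzaldehyde | O=Cc1cc(O)c(OC(C)(C)C#C)cc1Br | intermediate
12 | 2-bromo-5-hydroxy-4-[(2-methylbut-3-en-2-yl)oxy]benzaldehyde | O=Cc1cc(O)c(OC(C)(C)C=C)cc1Br | intermediate
13 | racemic 2-bromo-5-hydroxy-3-(3-methylbut-2-en-1-yl)-4-oxocyclohexa-1,5-diene-1-carbaldehyde | O=CC1=C(Br)C(CC=C(C)C)C(=O)C(O)=C1 | intermediate (not isolated)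
14 | 2-bromo-4,5-dihydroxy-3-(3-methylbut-2-en-1-yl)benzaldehyde | O=Cc1cc(O)c(O)c(CC=C(C)C)c1Br | intermediate (not isolated)
15 | 5-bromo-8-hydroxy-2,2-dimethylchroman-6-carbaldehyde | O=Cc1cc(O)c2OC(C)(C)CCc2c1Br | intermediate
16 | 5-bromo-8-(methoxymethoxy)-2,2-dimethylchroman-6-carbaldehyde | O=Cc1cc(OCOC)c2OC(C)(C)CCc2c1Br | intermediate
17 | racemic 2,2,2-tribromo-1-[5-bromo-8-(methoxymethoxy)-2,2-dimethylchroman-6-yl]ethanol (present as its potassium alkoxide) | OC(c1cc(OCOC)c2OC(C)(C)CCc2c1Br)C(Br)(Br)Br | intermediate (not isolated)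
18 | racemic 2,2-dibromo-3-[5-bromo-8-(methoxymethoxy)-2,2-dimethylchroman-6-yl]oxirane | BrC1(Br)OC1c1cc(OCOC)c2OC(C)(C)CCc2c1Br | intermediate (not isolated)
19 | racemic 2-[5-bromo-8-(methoxymethoxy)-2,2-dimethylchroman-6-yl]-2-hydroxyacetyl bromide | O=C(Br)C(O)c1cc(OCOC)c2OC(C)(C)CCc2c1Br | intermediate (not isolated)
20 | racemic 2-[5-bromo-8-(methoxymethoxy)-2,2-dimethylchroman-6-yl]-2-hydroxyacetic acid | OC(=O)C(O)c1cc(OCOC)c2OC(C)(C)CCc2c1Br | intermediate
21 | racemic methyl 2-[5-bromo-8-(methoxymethoxy)-2,2-dimethylchroman-6-yl]-2-hydroxyacetate | COC(=O)C(O)c1cc(OCOC)c2OC(C)(C)CCc2c1Br | intermediate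
22 | tributyl(3-methylbut-2-en-1-yl)stannane | CC(C)=CC[Sn](CCCC)(CCCC)CCCC | starting material
23 | racemic methyl 2-hydroxy-2-[8-(methoxymethoxy)-2,2-dimethyl-5-(3-methylbut-2-en-1-yl)chroman-6-yl]acetate | COC(=O)C(O)c1cc(OCOC)c2OC(C)(C)CCc2c1CC=C(C)C | intermediate
24 | racemic methyl 2-[(methanesulfonyl)oxy]-2-[8-(methoxymethoxy)-2,2-dimethyl-5-(3-methylbut-2-en-1-yl)chroman-6-yl]acetate | COC(=O)C(OS(C)(=O)=O)c1cc(OCOC)c2OC(C)(C)CCc2c1CC=C(C)C | intermediate (not isolated)
25 | racemic methyl 2-[2-formyl-3,5-bis(methoxymethoxy)-6-(2-methylbut-3-en-2-yl)phenoxy]-2-[8-(methoxymethoxy)-2,2-dimethyl-5-(3-methylbut-2-en-1-yl)chroman-6-yl]acetate | O=Cc1c(OCOC)cc(OCOC)c(C(C)(C)C=C)c1OC(C(=O)OC)c1cc(OCOC)c2OC(C)(C)CCc2c1CC=C(C)C | intermediate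
26 | hydroxy-enamine (Breslow intermediate) formed from the aldehyde carbon of 25 and the N-pentafluorophenyl pyrrolo-triazolylidene; racemic | OC(=C1N(c2c(F)c(F)c(F)c(F)c2F)N=C2CCCN12)c1c(OCOC)cc(OCOC)c(C(C)(C)C=C)c1OC(C(=O)OC)c1cc(OCOC)c2OC(C)(C)CCc2c1CC=C(C)C | intermediate (not isolated)
27 | racemic 5,7-bis(methoxymethoxy)-2-[8-(methoxymethoxy)-2,2-dimethyl-5-(3-methylbut-2-en-1-yl)chroman-6-yl]-8-(2-methylbut-3-en-2-yl)chroman-3,4-dione | C=CC(C)(C)c1c(OCOC)cc(OCOC)c2C(=O)C(=O)C(c3cc(OCOC)c4OC(C)(C)CCc4c3CC=C(C)C)Oc12 | intermediate (not isolated)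
28 | 3-hydroxy-5,7-bis(methoxymethoxy)-2-[8-(methoxymethoxy)-2,2-dimethyl-5-(3-methylbut-2-en-1-yl)chroman-6-yl]-8-(2-methylbut-3-en-2-yl)-4H-chromen-4-one (5,7,5'-tris-MOM ether of Broussoflavonol E) | C=CC(C)(C)c1c(OCOC)cc(OCOC)c2c(=O)c(O)c(-c3cc(OCOC)c4c(c3CC=C(C)C)CCC(C)(C)O4)oc12 | intermediate
29 | Broussoflavonol E (no stereocentre) | C=CC(C)(C)c1c(O)cc(O)c2c(=O)c(O)c(-c3cc(O)c4c(c3CC=C(C)C)CCC(C)(C)O4)oc12 | target

**Totals**

Total step count: 14.
Longest linear sequence: 10 steps (9 to 29: steps 5–14); the ring A branch (steps 1–4) joins at step 12.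

**Steps most likely to fail**

1. Step 13 (carbene-catalysed ring closure). The acyl anion equivalent may revert to the aldehyde faster than it acylates the ester, or carbonate may drive the C2 enolate into aldol closure and slow decomposition. The fallback is the classical chalcone route, which sets out from 8 and 16 and comes back at 28.
   - Addition of MeMgBr to 8 (THF, 0 °C) should give racemic 1-[2-hydroxy-4,6-bis(methoxymethoxy)-3-(2-methylbut-3-en-2-yl)phenyl]ethanol F1.
   - Benzylic oxidation with MnO2 (CH2Cl2) should give 1-[2-hydroxy-4,6-bis(methoxymethoxy)-3-(2-methylbut-3-en-2-yl)phenyl]ethanone F2.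
   - In parallel, Stille coupling of 16 with 22 (Pd(PPh3)4, DMF, 100 °C) should give 8-(methoxymethoxy)-2,2-dimethyl-5-(3-methylbut-2-en-1-yl)chroman-6-carbaldehyde F3.
   - Claisen–Schmidt condensation of F2 with F3 (KOH, EtOH, rt) should give the (E)-2'-hydroxychalcone F4.
   - Algar–Flynn–Oyamada oxidation (H2O2, NaOH, MeOH, 0 °C, kept cold to disfavour aurone formation) closes ring C and installs the 3-hydroxyl, giving 28.

2. Step 12 (etherification). Substitution between two hindered partners may be slow, the electron-rich benzylic mesylate may ionise with participation of the neighbouring prenyl alkene, or carbonate may trigger aldol closure of the product. The fallback is a Mitsunobu etherification under neutral conditions (PPh3, DIAD, toluene, 0 °C to rt), which sets out from 23 and 8 and comes back at 25. It activates the hydroxyl in place as an oxyphosphonium ion and needs neither a sulfonate nor a base. It makes no compound outside the list (entry F0).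

3. Step 11 (Stille prenylation). Oxidative addition at the bromide flanked by two substituents may be slow, and allyl transposition may deliver the branched 2-methylbut-3-en-2-yl isomer. The fallback separates C–C coupling from the choice of alkene substitution; it sets out from 21 and comes back at 23. Stille coupling of 21 with allyltributylstannane (Pd(PPh3)4, DMF, 100 °C), which has no regiochemical ambiguity, should give racemic methyl 2-[5-allyl-8-(methoxymethoxy)-2,2-dimethylchroman-6-yl]-2-hydroxyacetate F5. Olefin cross-metathesis of F5 with excess 2-methylbut-2-ene (second-generation Grubbs catalyst, CH2Cl2, 40 °C) then gives 23.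

**Further compounds**

F1 | step 13 | racemic 1-[2-hydroxy-4,6-bis(methoxymethoxy)-3-(2-methylbut-3-en-2-yl)phenyl]ethanol | CC(O)c1c(O)c(C(C)(C)C=C)c(OCOC)cc1OCOC
F2 | step 13 | 1-[2-hydroxy-4,6-bis(methoxymethoxy)-3-(2-methylbut-3-en-2-yl)phenyl]ethanone | CC(=O)c1c(O)c(C(C)(C)C=C)c(OCOC)cc1OCOC
F3 | step 13 | 8-(methoxymethoxy)-2,2-dimethyl-5-(3-methylbut-2-en-1-yl)chroman-6-carbaldehyde | O=Cc1cc(OCOC)c2OC(C)(C)CCc2c1CC=C(C)C
F4 | step 13 | (E)-1-[2-hydroxy-4,6-bis(methoxymethoxy)-3-(2-methylbut-3-en-2-yl)phenyl]-3-[8-(methoxymethoxy)-2,2-dimethyl-5-(3-methylbut-2-en-1-yl)chroman-6-yl]prop-2-en-1-one | O=C(/C=C/c1cc(OCOC)c2OC(C)(C)CCc2c1CC=C(C)C)c1c(O)c(C(C)(C)C=C)c(OCOC)cc1OCOC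
F0 | step 12 | none | none
F5 | step 11 | racemic methyl 2-[5-allyl-8-(methoxymethoxy)-2,2-dimethylchroman-6-yl]-2-hydroxyacetate | COC(=O)C(O)c1cc(OCOC)c2OC(C)(C)CCc2c1CC=C
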